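No constant of the scheme is known here, so one lumped constant has to be read from the runs.

all flasks: substrate 0.50 mM

| run | reagent | scavenger | remark | time |
|---|---|---|---|---|
| epsilon | 0.90 equiv | 1.5 equiv | run made earlier |  |
| zeta | 1.4 equiv | 1.5 equiv | run made earlier |  |
| flask | 1.80 equiv | 1.50 equiv |  | 5.0 min |

- epsilon (time / min: substrate / %, product / %): 0.250: 91.4, 8.1; 0.833: 78.1, 22.4; 1.33: 68.1, 33.3; 2.00: 57.5, 42.2; 3.00: 45.9, 54.8; 4.00: 37.6, 63.9; 5.00: 29.5, 70.5
- zeta (time / min: substrate / %, product / %): 0.417: 84.0, 15.5; 0.667: 76.9, 21.8; 1.00: 68.1, 31.6; 1.33: 60.1, 38.4; 2.00: 48.5, 52.4; 3.00: 34.3, 66.6; 5.00: 16.1, 83.0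

(standard deviation of a reading: 0.5 percentage points)

- leaving ligand is meant together with its idle adduct
- what may be going on: substrate <-> intermediate + leaving ligand; reagent + intermediate -> product; reagent + leaving ligand <-> idle adduct; scavenger + leaving ligand -> scavenged by-product
- the earlier runs do not show how much of reagent is bound; that part of a forecast is a guess

1. part of the substrate that has reacted at 5.0 min
2. share of the unused reagent that is free and not bound as idle adduct, at 5.0 min

Let a be the fraction of substrate left, c = 1 − a, and b and s the equivalents of reagent and scavenger left, each falling by c.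

1. With the main step alone, first order in substrate, reagent stays out of the rate. Epsilon and zeta should then agree at 5.00 min, and the flask should give zeta's 83.9 %. But substrate left is 29.5 % in epsilon and 16.1 % in zeta.

2. Adding the return of leaving ligand makes a pre-equilibrium: intermediate goes as a over free ligand, so the rate goes as ab over free ligand.

3. Adding the scavenger, which takes ligand at a rate proportional to s times free ligand, and holding ligand steady gives a rate proportional to √(abs). Then √a falls at G√(bs), where G is the lumped constant.

4. Adding the depletion, with b and s taken at mid-conversion, makes the fall straight: √a = 1 − Gt√(bs). Epsilon gives 0.115 /min and zeta 0.116 /min, so G = 0.116 /min.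

5. For the flask, zeta's conversion as a first guess gives c = 91.4 %, and a second pass gives 90.1 %. The earlier runs do not show bound reagent, so fr stays a guess.

The forecast gives c = 89.5 % (85.5 % to 93 %) and fr = 72 % (35 % to 95 %), holding that “more reagent suppresses that return”.

The flask gives c = 90.2 % and fr = 99.9 %.

    substrate ⇌ intermediate + leaving ligand (K = 6.77 × 10⁻⁹ M, k = 0.279 /s)
    reagent + intermediate → product (k = 11100 /M/s)
    reagent + leaving ligand ⇌ idle adduct, settled at all times (K = 445 /M)
    scavenger + leaving ligand → scavenged by-product (k = 517 /M/s)

At 1.39 min free leaving ligand in the flask falls back 38 times faster than it goes on, which is the return assumed above. Read back from the flask's c, G is 0.115 /min. In a neighbouring flask, the same but with 3.80 equiv of scavenger, G with b and s taken at mid-conversion puts √a at zero after an estimated 4.17 min, earlier than 5.0 min. That neighbouring flask gives c = 100 %.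

All runs were generated by integration with constants of no real substance; the scatter is artificial.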